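Atoms carry calamenene numbering, primed in the C5'-linked unit. Everything rests on cutting C1'–C8a', so that the saturated ring of that unit is made last by an acid-catalysed cation–olefin hydroarylation. In one operation the step closes the ring and sets C1'. It exploits that C8a' is ortho to O–C8' and para to the C6' methyl, with C5' blocked by ring A, and that C1' and C4' are both peri-flanked (OMe at C8', aryl at C5'), which enforces the trans-diaxial arrangement. The precursor is a biaryl: an intact 8-methoxycalamenene unit from (+)-menthone joined at C7 to an anisole carrying a (3R,5Z)-2-methylhept-5-en-3-yl chain.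

Key step: step 11

Remark: the C7–C5' axis bears four ortho substituents and the target structure does not define its configuration. The route leaves it uncontrolled, so compounds from 16 on may be mixtures of two atropisomers.

Step 1
Reactants: 1 (+)-menthone, (2R,5S)-5-methyl-2-(propan-2-yl)cyclohexan-1-one; 2 acrolein (prop-2-enal)
Product: 5 (3S,6R)-2-(1-hydroxyprop-2-en-1-yl)-3-methyl-1-(2-methylprop-2-en-1-yl)-6-(propan-2-yl)cyclohexan-1-ol as a mixture of epimers at C1 and C2 and at the carbinol carbon, via kinetic lithium enolate 3 (not isolated), via lithium aldolate 4 (not isolated)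
Conditions: LiN(i-Pr)2, THF, −78 °C; 2, −78 °C; then 2-methylallylmagnesium chloride (2.5 equiv), −78 to −20 °C; H2O
Reagents that add atoms: 2-methylallylmagnesium chloride, CC(=C)C[Mg]Cl
Why: Kinetic deprotonation takes a proton from the unhindered CH2 (C6 of menthone) and leaves the isopropyl-bearing α-centre alone, the enolate adds 1,2 to acrolein (directed aldol addition), and the allyl-type Grignard reagent should add to the hindered ketone of the aldolate faster than retro-aldol cleavage (Grignard addition); the three new centres form without control and all become sp2 in step 3, while the two menthone centres (future C4 and C1) are carried through.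

Step 2
Reactants: 5 the diene diol
Product: 6 (5R,8S)-3,8-dimethyl-5-(propan-2-yl)-1,4,4a,5,6,7,8,8a-octahydronaphthalene-1,4a-diol (epimer mixture at C1, C4a and C8a)
Conditions: second-generation Grubbs catalyst RuCl2(=CHPh)(H2IMes)(PCy3) (5 mol%), CH2Cl2, 40 °C
Reagents that add atoms: none
Why: Ring-closing metathesis of the vinyl carbinol with the 1,1-disubstituted methallyl alkene closes the future aromatic ring A as a trisubstituted cyclohexene with loss of ethene; free hydroxyl groups are tolerated and no stereocentre is formed or touched.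

Step 3
Reactants: 6 the bicyclic diol
Product: 8 (5R,8S)-3,8-dimethyl-5-(propan-2-yl)-5,6,7,8-tetrahydronaphthalen-1-ol [(1S,4R)-8-hydroxycalamenene], via hydroxy enone 7 (not isolated)
Conditions: Dess–Martin periodinane, CH2Cl2, 0 °C to rt; then TsOH·H2O (10 mol%), toluene, 60 °C
Reagents that add atoms: none
Why: Dess–Martin oxidation takes the secondary allylic alcohol to the enone and spares the tertiary alcohol, and acid then drives aldol-type dehydration through the enol of the new ketone (β-elimination towards C8a, not towards C4) followed by dienone-to-phenol tautomerisation, so ring A aromatises while C1 and C4 from menthone stay as they are.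

Step 4
Reactants: 8 (1S,4R)-8-hydroxycalamenene
Product: 9 (1S,4R)-8-methoxy-1,6-dimethyl-4-(propan-2-yl)-1,2,3,4-tetrahydronaphthalene
Conditions: MeI, K2CO3, acetone, reflux
Reagents that add atoms: iodomethane, CI
Why: Williamson ether synthesis of the phenol; the methyl ether directs the next lithiation and should survive every step up to step 12.

Step 5
Reactants: 9 the methyl ether
Product: 11 2-[(5R,8S)-1-methoxy-3,8-dimethyl-5-(propan-2-yl)-5,6,7,8-tetrahydronaphthalen-2-yl]-4,4,5,5-tetramethyl-1,3,2-dioxaborolane, via aryllithium 10 (not isolated)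
Conditions: s-BuLi, TMEDA, Et2O, −78 to 0 °C; then 2-isopropoxy-4,4,5,5-tetramethyl-1,3,2-dioxaborolane, −78 °C to rt; H2O
Reagents that add atoms: 2-isopropoxy-4,4,5,5-tetramethyl-1,3,2-dioxaborolane, CC(C)OB1OC(C)(C)C(C)(C)O1
Why: Directed ortho-metalation: the methoxy group directs lithiation to C7, its only free ortho position, and the aryllithium is trapped at boron (borylation); no stereocentre is involved.

Step 6
Reactants: 12 (3-methoxy-5-methylphenyl)boronic acid; 13 ethyl (2E)-4-methylpent-2-enoate
Product: 14 ethyl (3R)-3-(3-methoxy-5-methylphenyl)-4-methylpentanoate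
Conditions: Rh(acac)(C2H4)2 (3 mol%), (R)-BINAP (4.5 mol%), dioxane/H2O (10:1), 100 °C
Reagents that add atoms: none
Why: Hayashi–Miyaura rhodium-catalysed asymmetric 1,4-addition of an arylboronic acid to an (E)-enoate; the (R)-BINAP–rhodium aryl species is expected to add to the face of the β-isopropyl enoate that gives the (3R) centre (future C4'), under ligand control (the antipodal ligand would be taken if the facial sense proved opposite).

Step 7
Reactants: 14 the aryl ester
Product: 15 ethyl (3R)-3-(2-bromo-5-methoxy-3-methylphenyl)-4-methylpentanoate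
Conditions: NBS, MeCN, 0 °C to rt
Reagents that add atoms: N-bromosuccinimide, O=C1CCC(=O)N1Br
Why: Electrophilic aromatic bromination with NBS in acetonitrile should go para to the methoxy group, at the carbon between the methyl group and the side chain (future C5'), as is usual for 3,5-dialkylanisoles; the ester and the stereocentre are untouched.

Step 8
Reactants: 11 the boronate; 15 the aryl bromide
Product: 16 ethyl (3R)-3-{5-methoxy-2-[(5R,8S)-1-methoxy-3,8-dimethyl-5-(propan-2-yl)-5,6,7,8-tetrahydronaphthalen-2-yl]-3-methylphenyl}-4-methylpentanoate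
Conditions: Pd(OAc)2 (5 mol%), SPhos (10 mol%), K3PO4, toluene/H2O (10:1), 100 °C
Reagents that add atoms: none
Why: Suzuki–Miyaura cross-coupling with the dialkylbiarylphosphine SPhos, a ligand established for tetra-ortho-substituted biaryls, joins C7 to C5'; ester and methyl ethers tolerate K3PO4, no sp3 stereocentre is touched, and the new axis forms without control.

Step 9
Reactants: 16 the biaryl ester
Product: 17 (3R)-3-{5-methoxy-2-[(5R,8S)-1-methoxy-3,8-dimethyl-5-(propan-2-yl)-5,6,7,8-tetrahydronaphthalen-2-yl]-3-methylphenyl}-4-methylpentanal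
Conditions: i-Bu2AlH (1.1 equiv), CH2Cl2, −78 °C; then H2O
Reagents that add atoms: none
Why: Partial reduction of the ester with one equivalent of i-Bu2AlH at low temperature should stop at the aluminium hemiacetal, which gives the aldehyde on work-up; the β-stereocentre cannot epimerise.

Step 10
Reactants: 17 the biaryl aldehyde
Product: 18 (5R,8S)-1-methoxy-2-{4-methoxy-2-methyl-6-[(3R,5Z)-2-methylhept-5-en-3-yl]phenyl}-3,8-dimethyl-5-(propan-2-yl)-5,6,7,8-tetrahydronaphthalene
Conditions: ethyltriphenylphosphonium bromide, NaN(SiMe3)2, THF, 0 °C; then 17, −78 °C to rt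
Reagents that add atoms: ethyltriphenylphosphonium bromide, CC[P+](c1ccccc1)(c1ccccc1)c1ccccc1.[Br-]
Why: Wittig olefination with the non-stabilised ethylidene ylide should give mainly the (Z)-alkene (the geometry does not matter for step 11); the aldehyde has no α-stereocentre to lose.

Step 11
Reactants: 18 the biaryl alkene
Product: 20 (5R,8S)-1-methoxy-2-[(5S,8R)-4-methoxy-2,5-dimethyl-8-(propan-2-yl)-5,6,7,8-tetrahydronaphthalen-1-yl]-3,8-dimethyl-5-(propan-2-yl)-5,6,7,8-tetrahydronaphthalene, via C1' carbocation 19 (not isolated)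
Conditions: CF3SO3H (20 mol%), (CF3)2CHOH, 0 °C to rt
Reagents that add atoms: none
Why: Triflic acid protonates the C1'=C2' alkene, the C1' cation (in equilibrium with the C2' cation by 1,2-hydride shift) is attacked by C8a', the arene carbon ortho to the C8' methoxy group and para to the C6' methyl, and proton loss restores ring B; this is an acid-catalysed intramolecular alkene hydroarylation, a cation–olefin Friedel–Crafts cyclialkylation of the kind that turns 5-arylpent-2-enes into 1-methyltetralins. The ring (C8a', C4a', C4', C3', C2', C1') closes in the 6-endo-trig mode through a half-chair transition state. The step needs site selectivity between C8a' and C5' (both ortho to C4a') and between six- and five-membered closure: C5' is blocked by ring A, and closure from the C2' cation would give a five-membered ring with the arene double bond inside it, which is stereoelectronically poor, so the cations should funnel through C1'. The new centre C1' is controlled by C4' together with the two peri groups: the isopropyl group at C4' must sit pseudoaxial to avoid the aryl group at C5', the methyl group at C1' must sit pseudoaxial to avoid the methoxy group at C8' (1,3-allylic strain), and two pseudoaxial benzylic groups in a tetralin half-chair are trans, which is the (1'S,4'R) arrangement. The aryl methyl ethers, the tertiary benzylic C–H bonds and the stereocentres of the other unit should be inert to catalytic acid at this temperature.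

Step 12
Reactants: 20 the dimethyl ether
Product: 21 CNP0145304.1, (5R,8S)-2-[(5S,8R)-4-hydroxy-2,5-dimethyl-8-(propan-2-yl)-5,6,7,8-tetrahydronaphthalen-1-yl]-3,8-dimethyl-5-(propan-2-yl)-5,6,7,8-tetrahydronaphthalen-1-ol
Conditions: BBr3 (3 equiv), CH2Cl2, −78 °C to rt; then H2O
Reagents that add atoms: none
Why: Lewis-acid cleavage of both aryl methyl ethers by BBr3 (demethylation via the aryl dibromoborates) frees the two phenols; the benzylic stereocentres should not ionise under these conditions.

Compound list
1 | (+)-menthone, (2R,5S)-5-methyl-2-(propan-2-yl)cyclohexan-1-one | C[C@H]1CC[C@H](C(C)C)C(=O)C1 | starting material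
2 | acrolein (prop-2-enal) | C=CC=O | starting material
3 | lithium (3S,6R)-3-methyl-6-(propan-2-yl)cyclohex-1-en-1-olate (kinetic enolate) | C[C@H]1CC[C@H](C(C)C)C([O-])=C1.[Li+] | intermediate
4 | lithium 1-[(3R,6S)-6-methyl-2-oxo-3-(propan-2-yl)cyclohexyl]prop-2-en-1-olate (epimer mixture) | C[C@H]1CC[C@H](C(C)C)C(=O)C1C([O-])C=C.[Li+] | intermediate
5 | (3S,6R)-2-(1-hydroxyprop-2-en-1-yl)-3-methyl-1-(2-methylprop-2-en-1-yl)-6-(propan-2-yl)cyclohexan-1-ol (epimer mixture at the three new centres) | C[C@H]1CC[C@H](C(C)C)C(O)(CC(C)=C)C1C(O)C=C | intermediate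
6 | (5R,8S)-3,8-dimethyl-5-(propan-2-yl)-1,4,4a,5,6,7,8,8a-octahydronaphthalene-1,4a-diol (epimer mixture) | C[C@H]1CC[C@H](C(C)C)C2(O)CC(C)=CC(O)C12 | intermediate
7 | (5R,8S)-4a-hydroxy-3,8-dimethyl-5-(propan-2-yl)-4a,5,6,7,8,8a-hexahydronaphthalen-1(4H)-one (epimer mixture) | C[C@H]1CC[C@H](C(C)C)C2(O)CC(C)=CC(=O)C12 | intermediate
8 | (5R,8S)-3,8-dimethyl-5-(propan-2-yl)-5,6,7,8-tetrahydronaphthalen-1-ol, (1S,4R)-8-hydroxycalamenene | Cc1cc2c(c(O)c1)[C@@H](C)CC[C@@H]2C(C)C | intermediate
9 | (1S,4R)-8-methoxy-1,6-dimethyl-4-(propan-2-yl)-1,2,3,4-tetrahydronaphthalene | Cc1cc2c(c(OC)c1)[C@@H](C)CC[C@@H]2C(C)C | intermediate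
10 | [(5R,8S)-1-methoxy-3,8-dimethyl-5-(propan-2-yl)-5,6,7,8-tetrahydronaphthalen-2-yl]lithium | Cc1cc2c(c(OC)c1[Li])[C@@H](C)CC[C@@H]2C(C)C | intermediate
11 | 2-[(5R,8S)-1-methoxy-3,8-dimethyl-5-(propan-2-yl)-5,6,7,8-tetrahydronaphthalen-2-yl]-4,4,5,5-tetramethyl-1,3,2-dioxaborolane | Cc1cc2c(c(OC)c1B1OC(C)(C)C(C)(C)O1)[C@@H](C)CC[C@@H]2C(C)C | intermediate
12 | (3-methoxy-5-methylphenyl)boronic acid | COc1cc(C)cc(B(O)O)c1 | starting material
13 | ethyl (2E)-4-methylpent-2-enoate | CCOC(=O)/C=C/C(C)C | starting material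
14 | ethyl (3R)-3-(3-methoxy-5-methylphenyl)-4-methylpentanoate | CCOC(=O)C[C@@H](c1cc(C)cc(OC)c1)C(C)C | intermediate
15 | ethyl (3R)-3-(2-bromo-5-methoxy-3-methylphenyl)-4-methylpentanoate | CCOC(=O)C[C@@H](c1cc(OC)cc(C)c1Br)C(C)C | intermediate
16 | ethyl (3R)-3-{5-methoxy-2-[(5R,8S)-1-methoxy-3,8-dimethyl-5-(propan-2-yl)-5,6,7,8-tetrahydronaphthalen-2-yl]-3-methylphenyl}-4-methylpentanoate | CCOC(=O)C[C@@H](c1cc(OC)cc(C)c1-c1c(C)cc2c(c1OC)[C@@H](C)CC[C@@H]2C(C)C)C(C)C | intermediate
17 | (3R)-3-{5-methoxy-2-[(5R,8S)-1-methoxy-3,8-dimethyl-5-(propan-2-yl)-5,6,7,8-tetrahydronaphthalen-2-yl]-3-methylphenyl}-4-methylpentanal | O=CC[C@@H](c1cc(OC)cc(C)c1-c1c(C)cc2c(c1OC)[C@@H](C)CC[C@@H]2C(C)C)C(C)C | intermediate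
18 | (5R,8S)-1-methoxy-2-{4-methoxy-2-methyl-6-[(3R,5Z)-2-methylhept-5-en-3-yl]phenyl}-3,8-dimethyl-5-(propan-2-yl)-5,6,7,8-tetrahydronaphthalene | C/C=C\C[C@@H](c1cc(OC)cc(C)c1-c1c(C)cc2c(c1OC)[C@@H](C)CC[C@@H]2C(C)C)C(C)C | intermediate
19 | secondary C1' carbocation of 18 (heptan-2-ylium ion) as its triflate ion pair | C[CH+]CC[C@@H](c1cc(OC)cc(C)c1-c1c(C)cc2c(c1OC)[C@@H](C)CC[C@@H]2C(C)C)C(C)C.[O-]S(=O)(=O)C(F)(F)F | intermediate
20 | (5R,8S)-1-methoxy-2-[(5S,8R)-4-methoxy-2,5-dimethyl-8-(propan-2-yl)-5,6,7,8-tetrahydronaphthalen-1-yl]-3,8-dimethyl-5-(propan-2-yl)-5,6,7,8-tetrahydronaphthalene | Cc1cc2c(c(OC)c1-c1c(C)cc(OC)c3c1[C@@H](C(C)C)CC[C@@H]3C)[C@@H](C)CC[C@@H]2C(C)C | intermediate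
21 | CNP0145304.1, (5R,8S)-2-[(5S,8R)-4-hydroxy-2,5-dimethyl-8-(propan-2-yl)-5,6,7,8-tetrahydronaphthalen-1-yl]-3,8-dimethyl-5-(propan-2-yl)-5,6,7,8-tetrahydronaphthalen-1-ol | Cc1cc2c(c(O)c1-c1c(C)cc(O)c3c1[C@@H](C(C)C)CC[C@@H]3C)[C@@H](C)CC[C@@H]2C(C)C | target

Total step count: 12.
Longest linear sequence: 10 steps (steps 1–5 and 8–12, from (+)-menthone); the other branch (steps 6–7, then 8–12) is 7 steps.

Steps most likely to fail

Step 11. The cation may migrate along the chain by hydride shifts before the ring closes (or a five-membered ring may close from C2'), and facial discrimination at C1' may be incomplete. The fallback replaces the free cation by a stereospecific displacement. It sets out from aldehyde 17. Wittig reaction with (methoxymethylene)triphenylphosphorane should give the enol ether F1, and aqueous HCl in THF hydrolyses it to the one-carbon-longer aldehyde F2. Catalytic asymmetric methyl addition (Me2Zn, Ti(O-i-Pr)4, the enantiomer of trans-1,2-bis(trifluoromethanesulfonamido)cyclohexane that gives the R carbinol) should give the (2R,5R)-alcohol F3. MsCl and Et3N convert it into the mesylate F4. Warming F4 in (CF3)2CHOH with 2,6-lutidine should let C8a' displace the mesylate with inversion (aryl-assisted Friedel–Crafts alkylation), which gives the (1'S) centre and returns to the route at 20.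

Step 8. Transmetalation of the doubly ortho-substituted boronate may be slower than its protodeboronation, and reductive elimination to the tetra-ortho-substituted biaryl may stall. The fallback gives up boron, base and water. It sets out from aryllithium 10, which is transmetalated with ZnCl2 to the arylzinc chloride F5. Negishi coupling of F5 with bromide 15 (Pd2(dba)3, RuPhos, THF/NMP, 70 °C), a method established for tetra-ortho-substituted biaryls and compatible with the ester, returns to the route at 16.

Step 5. Deprotonation may occur at a benzylic position (the C6 methyl or C1–H) or stay incomplete at C7, which lies between the methoxy and methyl groups. The fallback fixes the position by halogen instead of by deprotonation. It sets out from phenol 8. Amine-mediated ortho-bromination (NBS, catalytic i-Pr2NH, CH2Cl2) should give the 7-bromophenol F6, and MeI with K2CO3 gives the bromo methyl ether F7. Bromine–lithium exchange (n-BuLi, THF, −78 °C) then returns to the route at aryllithium 10, which is borylated as in step 5.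

Further compounds
F1 | step 11 | (5R,8S)-1-methoxy-2-{4-methoxy-2-[(3R)-6-methoxy-2-methylhex-5-en-3-yl]-6-methylphenyl}-3,8-dimethyl-5-(propan-2-yl)-5,6,7,8-tetrahydronaphthalene (E/Z mixture) | COC=CC[C@@H](c1cc(OC)cc(C)c1-c1c(C)cc2c(c1OC)[C@@H](C)CC[C@@H]2C(C)C)C(C)C
F2 | step 11 | (4R)-4-{5-methoxy-2-[(5R,8S)-1-methoxy-3,8-dimethyl-5-(propan-2-yl)-5,6,7,8-tetrahydronaphthalen-2-yl]-3-methylphenyl}-5-methylhexanal | O=CCC[C@@H](c1cc(OC)cc(C)c1-c1c(C)cc2c(c1OC)[C@@H](C)CC[C@@H]2C(C)C)C(C)C
F3 | step 11 | (2R,5R)-5-{5-methoxy-2-[(5R,8S)-1-methoxy-3,8-dimethyl-5-(propan-2-yl)-5,6,7,8-tetrahydronaphthalen-2-yl]-3-methylphenyl}-6-methylheptan-2-ol | C[C@@H](O)CC[C@@H](c1cc(OC)cc(C)c1-c1c(C)cc2c(c1OC)[C@@H](C)CC[C@@H]2C(C)C)C(C)C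
F4 | step 11 | (2R,5R)-5-{5-methoxy-2-[(5R,8S)-1-methoxy-3,8-dimethyl-5-(propan-2-yl)-5,6,7,8-tetrahydronaphthalen-2-yl]-3-methylphenyl}-6-methylheptan-2-yl methanesulfonate | C[C@@H](OS(C)(=O)=O)CC[C@@H](c1cc(OC)cc(C)c1-c1c(C)cc2c(c1OC)[C@@H](C)CC[C@@H]2C(C)C)C(C)C
F5 | step 8 | chloro[(5R,8S)-1-methoxy-3,8-dimethyl-5-(propan-2-yl)-5,6,7,8-tetrahydronaphthalen-2-yl]zinc | Cc1cc2c(c(OC)c1[Zn]Cl)[C@@H](C)CC[C@@H]2C(C)C
F6 | step 5 | (5R,8S)-2-bromo-3,8-dimethyl-5-(propan-2-yl)-5,6,7,8-tetrahydronaphthalen-1-ol | Cc1cc2c(c(O)c1Br)[C@@H](C)CC[C@@H]2C(C)C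
F7 | step 5 | (1S,4R)-7-bromo-8-methoxy-1,6-dimethyl-4-(propan-2-yl)-1,2,3,4-tetrahydronaphthalene | Cc1cc2c(c(OC)c1Br)[C@@H](C)CC[C@@H]2C(C)C
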